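**Retrosynthetic overview** (carotenoid locants; unprimed = 3,4-dihydroxy-β-ring half, primed = 3'-hydroxy-ε-ring half)
1. The C40 chain is cut at the C12'–C13' single bond into a C16 (E)-alkenyl bromide (ε ring + C7'–C12') and a C24 (E)-enol triflate (C13'–C7 hexaene + β ring); the two are joined by a reductive nickel/palladium cross-electrophile coupling, and desilylation ends the route.
2. Enabling feature: C12' is the CH terminus of the triene on the ε ring and C13' is the methyl-bearing head of the hexaene on the β ring. Both are sp2 carbons; C13' is the ketone carbon of an acetoacetate unit and so is available as a stereodefined enol triflate. The undecaene is oxidation-labile but inert to zinc, so two electrophilic alkenyl carbons can be united reductively.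
3. The C24 triflate comes from a C20 aldehyde (two Horner–Wadsworth–Emmons/DIBAL cycles on the ring ketone) plus a C4 triflate phosphonate from ethyl acetoacetate; the C16 bromide comes from the C15 aldehyde by Takai olefination.
4. No ring is formed: both six-membered rings come from one precursor, (3S,6R)-3-hydroxy-α-ionone (from (R)-α-ionone by allylic oxidation and CBS reduction). The ε ring keeps it as such; the β ring is reached by hydroxyl-directed epoxidation and vinylogous E1cB opening, which sets the cis-3,4-diol and erases C6.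

Key step: step 20

Remark: (R)-α-ionone is taken as a purchasable single enantiomer (fermentation-derived flavour ingredient).

**Route**

Step 1
Reactants: 1 (R)-α-ionone, (3E)-4-[(1R)-2,6,6-trimethylcyclohex-2-en-1-yl]but-3-en-2-one
Product: 2 (R)-α-ionone ethylene ketal, 2-methyl-2-{(E)-2-[(1R)-2,6,6-trimethylcyclohex-2-en-1-yl]ethenyl}-1,3-dioxolane
Conditions: Me3SiOCH2CH2OSiMe3, Me3SiOTf (2 mol%), CH2Cl2, −78→−20 °C
Reagents that add atoms: 1,2-bis(trimethylsilyloxy)ethane, C[Si](C)(C)OCCO[Si](C)(C)C
Why: Silyl-transfer ketalisation under kinetic, low-temperature conditions masks the enone carbonyl without migration of the C7=C8 bond, so the C6 stereocentre of 1 should stay untouched.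

Step 2
Reactants: 2 (R)-α-ionone ethylene ketal
Product: 3 (6R)-3-oxo-α-ionone ethylene ketal, (4R)-3,5,5-trimethyl-4-[(E)-2-(2-methyl-1,3-dioxolan-2-yl)ethenyl]cyclohex-2-en-1-one
Conditions: Rh2(cap)4 (1 mol%), t-BuOOH (70% aq., 5 equiv), ClCH2CH2Cl, 40 °C
Reagents that add atoms: tert-butyl hydroperoxide, CC(C)(C)OO
Why: Radical allylic C–H oxidation by tert-butylperoxyl radicals (dirhodium caprolactamate/hydroperoxide allylic oxidation) should convert the only ring allylic CH2 (C3) into the enone, and the base-free medium should leave the now γ-acidic C6–H configurationally intact.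

Step 3
Reactants: 3 (6R)-3-oxo-α-ionone ethylene ketal
Product: 4 (3S,6R)-3-hydroxy-α-ionone ethylene ketal, (1S,4R)-3,5,5-trimethyl-4-[(E)-2-(2-methyl-1,3-dioxolan-2-yl)ethenyl]cyclohex-2-en-1-ol (hydroxyl cis to the side chain)
Conditions: (R)-Me-CBS oxazaborolidine (0.2 equiv), BH3·SMe2 (0.7 equiv), THF, −20 °C; MeOH, then aq. NH4Cl
Reagents that add atoms: none
Why: Corey–Bakshi–Shibata reduction: the (R)-catalyst (alkenyl branch as the large group) should deliver hydride to the face that gives the S carbinol, which is also the face anti to the C6 side chain, so reagent and substrate preferences should reinforce and set C3 (S) cis to the chain.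

Step 4
Reactants: 4 (3S,6R)-3-hydroxy-α-ionone ethylene ketal
Product: 5 (3S,6R)-3-hydroxy-α-ionone, (3E)-4-[(1R,4S)-4-hydroxy-2,6,6-trimethylcyclohex-2-en-1-yl]but-3-en-2-one
Conditions: oxalic acid (10 mol%), THF/H2O, 20 °C
Reagents that add atoms: water, O
Why: Acid-catalysed hydrolysis of the allylic ketal should proceed under conditions too weak to ionise the ring allylic alcohol or to enolise toward C6.

Step 5
Reactants: 5 (3S,6R)-3-hydroxy-α-ionone; 6 diethyl (cyanomethyl)phosphonate
Product: 7 (2E,4E)-5-[(1R,4S)-4-hydroxy-2,6,6-trimethylcyclohex-2-en-1-yl]-3-methylpenta-2,4-dienenitrile (C15 nitrile of the ε half)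
Conditions: 6 (1.6 equiv), NaH (1.5 equiv), THF, 0 °C; then 5, 0→25 °C
Reagents that add atoms: none
Why: Horner–Wadsworth–Emmons olefination of the methyl ketone should give mainly the 9'E nitrile (minor 9'Z isomer to be removed by chromatography); with 6 in excess over NaH the hydroxyl is not deprotonated and the base-sensitive C6'–H is spared.

Step 6
Reactants: 7 C15 nitrile of the ε half
Product: 9 (2E,4E)-5-[(1R,4S)-4-hydroxy-2,6,6-trimethylcyclohex-2-en-1-yl]-3-methylpenta-2,4-dienal (C15 aldehyde of the ε half), via O,N-bis(diisobutylalumanyl) aldimine 8 (not isolated)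
Conditions: i-Bu2AlH (2.5 equiv), CH2Cl2, −78 °C; then aq. potassium sodium tartrate, 0 °C
Reagents that add atoms: water, O
Why: Partial reduction of a nitrile: after the hydroxyl proton is consumed, one hydride adds to the nitrile to give an N-aluminated aldimine that resists further reduction and is hydrolysed to the dienal on work-up.

Step 7
Reactants: 9 C15 aldehyde of the ε half
Product: 10 (1S,4R)-4-[(1E,3E,5E)-6-bromo-3-methylhexa-1,3,5-trien-1-yl]-3,5,5-trimethylcyclohex-2-en-1-ol (C16 alkenyl bromide)
Conditions: CrBr2 (6 equiv), CHBr3 (2 equiv), THF, 0→25 °C, dark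
Reagents that add atoms: bromoform, BrC(Br)Br
Why: Takai olefination: the gem-dichromium species from bromoform adds to the aldehyde and eliminates to the E-alkenyl bromide; the bromide salt of chromium avoids halide scrambling and the free hydroxyl should be tolerated.

Step 8
Reactants: 5 (3S,6R)-3-hydroxy-α-ionone
Product: 11 (3S,4S,5R,6R)-4,5-epoxy-3-hydroxy-4,5-dihydro-α-ionone (epoxide oxygen cis to the 3-hydroxyl)
Conditions: VO(acac)2 (5 mol%), t-BuOOH (1.5 equiv, in decane), CH2Cl2, 0→20 °C
Reagents that add atoms: tert-butyl hydroperoxide, CC(C)(C)OO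
Why: Hydroxyl-directed epoxidation of a cyclic allylic alcohol: the vanadium-bound alkylperoxide should deliver oxygen to C4=C5 from the face of the C3 hydroxyl, setting C4 (and the transient C5) cis to C3–OH, while the electron-poor enone alkene does not react.

Step 9
Reactants: 11 epoxy alcohol
Product: 12 (3S,4R)-3,4-dihydroxy-β-ionone, (3E)-4-[(3R,4S)-3,4-dihydroxy-2,6,6-trimethylcyclohex-1-en-1-yl]but-3-en-2-one (cis-diol)
Conditions: NaOMe (0.3 equiv), MeOH, 0→20 °C
Reagents that add atoms: none
Why: Vinylogous E1cB epoxide opening: γ-deprotonation at C6 gives the dienolate, which expels the C5–O bond to form the conjugated C5=C6 dienone; the C4–O bond is not broken, so the cis-3,4-diol is retained while the no longer needed C6 stereocentre is erased.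

Step 10
Reactants: 12 (3S,4R)-3,4-dihydroxy-β-ionone
Product: 13 (3E)-4-[(3R,4S)-3,4-bis{[tert-butyl(dimethyl)silyl]oxy}-2,6,6-trimethylcyclohex-1-en-1-yl]but-3-en-2-one
Conditions: t-BuMe2SiOTf (2.6 equiv), 2,6-lutidine (4 equiv), CH2Cl2, −40→0 °C
Reagents that add atoms: tert-butyldimethylsilyl trifluoromethanesulfonate, CC(C)(C)[Si](C)(C)OS(=O)(=O)C(F)(F)F
Why: Silylation with the silyl triflate and a hindered pyridine base should protect both hydroxyls of the hindered cis-diol as fluoride-labile ethers that withstand the coming base and hydride steps.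

Step 11
Reactants: 13 bis-silyl ether ketone; 6 diethyl (cyanomethyl)phosphonate
Product: 14 (2E,4E)-5-[(3R,4S)-3,4-bis{[tert-butyl(dimethyl)silyl]oxy}-2,6,6-trimethylcyclohex-1-en-1-yl]-3-methylpenta-2,4-dienenitrile (C15 nitrile of the β half)
Conditions: 6 (1.6 equiv), NaH (1.5 equiv), THF, 0→25 °C
Reagents that add atoms: none
Why: Horner–Wadsworth–Emmons olefination of the dienyl methyl ketone should give mainly the 9E nitrile, the minor 9Z isomer being removable by chromatography.

Step 12
Reactants: 14 C15 nitrile of the β half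
Product: 16 (2E,4E)-5-[(3R,4S)-3,4-bis{[tert-butyl(dimethyl)silyl]oxy}-2,6,6-trimethylcyclohex-1-en-1-yl]-3-methylpenta-2,4-dienal (C15 aldehyde of the β half), via N-diisobutylalumanyl aldimine 15 (not isolated)
Conditions: i-Bu2AlH (1.3 equiv), CH2Cl2, −78 °C; then aq. potassium sodium tartrate, 0 °C
Reagents that add atoms: water, O
Why: Partial reduction of the nitrile stops at the N-aluminated aldimine, which is hydrolysed to the aldehyde on work-up; silyl ethers are inert to the hydride.

Step 13
Reactants: 16 C15 aldehyde of the β half; 17 diethyl [(2E)-3-cyano-2-methylprop-2-en-1-yl]phosphonate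
Product: 18 (2E,4E,6E,8E)-9-[(3R,4S)-3,4-bis{[tert-butyl(dimethyl)silyl]oxy}-2,6,6-trimethylcyclohex-1-en-1-yl]-3,7-dimethylnona-2,4,6,8-tetraenenitrile (C20 nitrile)
Conditions: 17 (1.5 equiv), NaH (1.4 equiv), THF, 0→25 °C
Reagents that add atoms: none
Why: Horner–Wadsworth–Emmons olefination with the vinylogous C5 phosphonate forms C11=C12 with E geometry and brings in C12–C15 with the C13 methyl; the delocalised anion equilibrates, so the 13E nitrile is expected as the main product (minor 13Z isomer to be removed by chromatography).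

Step 14
Reactants: 18 C20 nitrile
Product: 20 (2E,4E,6E,8E)-9-[(3R,4S)-3,4-bis{[tert-butyl(dimethyl)silyl]oxy}-2,6,6-trimethylcyclohex-1-en-1-yl]-3,7-dimethylnona-2,4,6,8-tetraenal (C20 aldehyde), via N-diisobutylalumanyl aldimine 19 (not isolated)
Conditions: i-Bu2AlH (1.3 equiv), CH2Cl2, −78 °C; then aq. potassium sodium tartrate, 0 °C
Reagents that add atoms: water, O
Why: Partial reduction of the conjugated nitrile to the aldehyde through the hydrolysable N-aluminated aldimine, as in steps 6 and 12.

Step 15
Reactants: 21 ethyl acetoacetate (ethyl 3-oxobutanoate)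
Product: 22 ethyl (2E)-3-{[(trifluoromethyl)sulfonyl]oxy}but-2-enoate
Conditions: (CF3SO2)2O (1.3 equiv), aq. Me4NOH (25%), toluene, 5 °C
Reagents that add atoms: trifluoromethanesulfonic anhydride, O=S(=O)(OS(=O)(=O)C(F)(F)F)C(F)(F)F
Why: Biphasic (Schotten–Baumann-type) O-triflation of the β-keto ester with a non-coordinating ammonium counter-ion goes through the open, dipole-minimised enolate and should give the E enol triflate (triflate trans to the ester).

Step 16
Reactants: 22 E enol triflate ester
Product: 23 (2E)-4-hydroxybut-2-en-2-yl trifluoromethanesulfonate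
Conditions: i-Bu2AlH (2.2 equiv), CH2Cl2, −78 °C
Reagents that add atoms: none
Why: 1,2-Reduction of the conjugated ester to the allylic alcohol at low temperature, to which the alkenyl triflate should be inert.

Step 17
Reactants: 23 allylic alcohol
Product: 24 (2E)-4-bromobut-2-en-2-yl trifluoromethanesulfonate
Conditions: CBr4 (1.2 equiv), PPh3 (1.2 equiv), CH2Cl2, 0 °C
Reagents that add atoms: carbon tetrabromide, BrC(Br)(Br)Br
Why: Appel bromination converts the primary allylic alcohol into the bromide under neutral conditions with the alkene geometry retained.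

Step 18
Reactants: 24 allylic bromide
Product: 25 diethyl [(2E)-3-{[(trifluoromethyl)sulfonyl]oxy}but-2-en-1-yl]phosphonate
Conditions: P(OEt)3 (3 equiv, neat), 90 °C
Reagents that add atoms: triethyl phosphite, CCOP(OCC)OCC
Why: Michaelis–Arbuzov reaction at the primary allylic bromide gives the allylic phosphonate; the alkenyl triflate should not react with the phosphite at this temperature.

Step 19
Reactants: 20 C20 aldehyde; 25 triflate phosphonate
Product: 26 (2E,4E,6E,8E,10E,12E)-13-[(3R,4S)-3,4-bis{[tert-butyl(dimethyl)silyl]oxy}-2,6,6-trimethylcyclohex-1-en-1-yl]-7,11-dimethyltrideca-2,4,6,8,10,12-hexaen-2-yl trifluoromethanesulfonate (C24 enol triflate)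
Conditions: 25 (1.3 equiv), LiN(SiMe3)2 (1.25 equiv), THF, −78 °C; then 20, −78→0 °C
Reagents that add atoms: none
Why: Horner–Wadsworth–Emmons olefination of the polyenal with the lithiated allylic phosphonate should form C15=C15' with E geometry; the E enol triflate holds the sulfonyl group away from the carbanion and the low temperature should suppress base-induced loss of triflate.

Step 20
Reactants: 10 C16 alkenyl bromide; 26 C24 enol triflate
Product: 27 (3S,4R,3'S,6'R)-3,4-bis-O-[tert-butyl(dimethyl)silyl]-β,ε-carotene-3,4,3'-triol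
Conditions: NiBr2(bpy) (5 mol%), PdCl2(dppp) (5 mol%), Zn dust (2 equiv), DMF, 30 °C, Ar, dark
Reagents that add atoms: none
Why: A zerovalent palladium–dppp species inserts selectively into the C13'–OTf bond of 26 and a zerovalent nickel–bipyridine species into the C12'–Br bond of 10; alkenyl transfer from nickel to palladium gives a dialkenyl palladium complex that reductively eliminates the C12'–C13' single bond, and zinc returns both metals to the zerovalent state. The closest known reaction type is the multimetallic nickel/palladium cross-electrophile (cross-Ullmann) coupling of alkenyl bromides with alkenyl triflates to 1,3-dienes, here uniting two electrophilic sp2 carbons of like polarity. No ring is closed and no stereocentre is created; the four existing stereocentres are remote and untouched. The step needs cross- over homo-selectivity, which rests on the orthogonal preference of the phosphine–palladium catalyst for the triflate and of the bipyridine–nickel catalyst for the bromide, and it needs retention of E geometry at C11'=C12' and C13'=C14', which should follow from stereoretentive oxidative addition and reductive elimination at two unhindered E-alkenyl termini. The medium is reducing, which the oxidation-prone polyene tolerates (zinc is far too weak to reduce a conjugated polyene), and the free C3' hydroxyl and the silyl ethers should be inert to zinc in DMF.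

Step 21
Reactants: 27 bis-silyl ether of the carotenoid
Product: 28 (3S,4R,3'S,6'R)-β,ε-carotene-3,4,3'-triol (target)
Conditions: Bu4NF (4 equiv), THF, 0→25 °C, Ar, dark
Reagents that add atoms: none
Why: Fluoride-induced desilylation cleaves both silyl ethers under non-acidic conditions, which the acid-labile allylic C4 and C3' hydroxyls and the polyene should tolerate.

**Compound list**
1 | (R)-α-ionone | CC1=CCCC(C)(C)[C@H]1/C=C/C(C)=O | starting material
2 | (R)-α-ionone ethylene ketal | CC1=CCCC(C)(C)[C@H]1/C=C/C1(C)OCCO1 | intermediate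
3 | (6R)-3-oxo-α-ionone ethylene ketal | CC1=CC(=O)CC(C)(C)[C@H]1/C=C/C1(C)OCCO1 | intermediate
4 | (3S,6R)-3-hydroxy-α-ionone ethylene ketal | CC1=C[C@@H](O)CC(C)(C)[C@H]1/C=C/C1(C)OCCO1 | intermediate
5 | (3S,6R)-3-hydroxy-α-ionone | CC1=C[C@@H](O)CC(C)(C)[C@H]1/C=C/C(C)=O | intermediate
6 | diethyl (cyanomethyl)phosphonate | CCOP(=O)(CC#N)OCC | starting material
7 | C15 hydroxy nitrile of the ε half | CC1=C[C@@H](O)CC(C)(C)[C@H]1/C=C/C(C)=C/C#N | intermediate
8 | O,N-bis(diisobutylalumanyl) aldimine from 7 | CC1=C[C@@H](O[Al](CC(C)C)CC(C)C)CC(C)(C)[C@H]1/C=C/C(C)=C/C=N[Al](CC(C)C)CC(C)C | intermediate (not isolated)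
9 | C15 hydroxy aldehyde of the ε half | CC1=C[C@@H](O)CC(C)(C)[C@H]1/C=C/C(C)=C/C=O | intermediate
10 | C16 (E)-alkenyl bromide | CC1=C[C@@H](O)CC(C)(C)[C@H]1/C=C/C(C)=C/C=C/Br | intermediate
11 | (3S,4S,5R,6R)-4,5-epoxy-3-hydroxy-4,5-dihydro-α-ionone | C[C@]12O[C@H]1[C@@H](O)CC(C)(C)[C@H]2/C=C/C(C)=O | intermediate
12 | (3S,4R)-3,4-dihydroxy-β-ionone (cis-diol) | CC(=O)/C=C/C1=C(C)[C@@H](O)[C@@H](O)CC1(C)C | intermediate
13 | bis-TBS ether of 12 | CC(=O)/C=C/C1=C(C)[C@@H](O[Si](C)(C)C(C)(C)C)[C@@H](O[Si](C)(C)C(C)(C)C)CC1(C)C | intermediate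
14 | C15 nitrile of the β half | N#C/C=C(C)/C=C/C1=C(C)[C@@H](O[Si](C)(C)C(C)(C)C)[C@@H](O[Si](C)(C)C(C)(C)C)CC1(C)C | intermediate
15 | N-diisobutylalumanyl aldimine from 14 | CC(C)C[Al](CC(C)C)N=C/C=C(C)/C=C/C1=C(C)[C@@H](O[Si](C)(C)C(C)(C)C)[C@@H](O[Si](C)(C)C(C)(C)C)CC1(C)C | intermediate (not isolated)
16 | C15 aldehyde of the β half | O=C/C=C(C)/C=C/C1=C(C)[C@@H](O[Si](C)(C)C(C)(C)C)[C@@H](O[Si](C)(C)C(C)(C)C)CC1(C)C | intermediate
17 | diethyl [(2E)-3-cyano-2-methylprop-2-en-1-yl]phosphonate | CCOP(=O)(OCC)C/C(C)=C/C#N | starting material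
18 | C20 nitrile | N#C/C=C(C)/C=C/C=C(C)/C=C/C1=C(C)[C@@H](O[Si](C)(C)C(C)(C)C)[C@@H](O[Si](C)(C)C(C)(C)C)CC1(C)C | intermediate
19 | N-diisobutylalumanyl aldimine from 18 | CC(C)C[Al](CC(C)C)N=C/C=C(C)/C=C/C=C(C)/C=C/C1=C(C)[C@@H](O[Si](C)(C)C(C)(C)C)[C@@H](O[Si](C)(C)C(C)(C)C)CC1(C)C | intermediate (not isolated)
20 | C20 aldehyde | O=C/C=C(C)/C=C/C=C(C)/C=C/C1=C(C)[C@@H](O[Si](C)(C)C(C)(C)C)[C@@H](O[Si](C)(C)C(C)(C)C)CC1(C)C | intermediate
21 | ethyl acetoacetate | CCOC(=O)CC(C)=O | starting material
22 | ethyl (2E)-3-{[(trifluoromethyl)sulfonyl]oxy}but-2-enoate | CCOC(=O)/C=C(C)/OS(=O)(=O)C(F)(F)F | intermediate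
23 | (2E)-4-hydroxybut-2-en-2-yl trifluoromethanesulfonate | OC/C=C(C)/OS(=O)(=O)C(F)(F)F | intermediate
24 | (2E)-4-bromobut-2-en-2-yl trifluoromethanesulfonate | BrC/C=C(C)/OS(=O)(=O)C(F)(F)F | intermediate
25 | diethyl [(2E)-3-{[(trifluoromethyl)sulfonyl]oxy}but-2-en-1-yl]phosphonate | CCOP(=O)(OCC)C/C=C(C)/OS(=O)(=O)C(F)(F)F | intermediate
26 | C24 (E)-enol triflate | FC(F)(F)S(=O)(=O)O/C(C)=C/C=C/C=C(C)/C=C/C=C(C)/C=C/C1=C(C)[C@@H](O[Si](C)(C)C(C)(C)C)[C@@H](O[Si](C)(C)C(C)(C)C)CC1(C)C | intermediate
27 | (3S,4R,3'S,6'R)-3,4-bis-O-TBS-β,ε-carotene-3,4,3'-triol | CC1=C[C@@H](O)CC(C)(C)[C@H]1/C=C/C(C)=C/C=C/C(C)=C/C=C/C=C(C)/C=C/C=C(C)/C=C/C1=C(C)[C@@H](O[Si](C)(C)C(C)(C)C)[C@@H](O[Si](C)(C)C(C)(C)C)CC1(C)C | intermediate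
28 | (3S,4R,3'S,6'R)-β,ε-carotene-3,4,3'-triol | CC1=C[C@@H](O)CC(C)(C)[C@H]1/C=C/C(C)=C/C=C/C(C)=C/C=C/C=C(C)/C=C/C=C(C)/C=C/C1=C(C)[C@@H](O)[C@@H](O)CC1(C)C | target

**Totals and risks**

Total step count: 21. Longest linear sequence: 14 steps (1, 2, 3, 4, 8, 9, 10, 11, 12, 13, 14, 19, 20, 21).

Steps most likely to fail:

Step 20. What may go wrong: loss of cross-selectivity (homocoupling of either electrophile), hydrodehalogenation at the alkenyl–nickel stage, or E/Z erosion at C11'=C12'. Fallback: a conventional nucleophile–electrophile union. Setting out from 9, a boron variant of the Takai olefination (Cl2CHB(pin), CrCl2, LiI, THF) should give the (E)-alkenyl pinacol boronate F1. Suzuki–Miyaura coupling of this boronate with the triflate 26 (Pd(PPh3)4, aq. K3PO4, THF, 25 °C) then comes back to the route at 27.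

Step 19. What may go wrong: base-induced loss of triflate from the phosphonate anion (elimination toward an allene, sulfonyl transfer) before olefination. Fallback: the strongly basic carbanion is abandoned. Setting out from 24, quaternisation with PPh3 (toluene, 40 °C) gives the phosphonium bromide F2. Wittig olefination of 20 with this salt in 1,2-epoxybutane, where the bromide opens the epoxide and the resulting alkoxide releases the ylide at near-neutral pH, followed by separation or thermal equilibration of any 15Z isomer, comes back to the route at 26.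

Step 8. What may go wrong: slow or unselective oxygen delivery, because the hydroxyl-bearing face is also the face of the C6 side chain, with competing oxidation of the allylic alcohol to the enone. Fallback: intramolecular oxygen delivery from a tethered carbonate. Setting out from 5, acylation (Boc2O, DMAP, MeCN) gives the tert-butyl carbonate F3. Iodocyclisation (IBr, toluene, −80 °C) places iodine on the open face and the carbonate oxygen on C4, necessarily cis to C3–O, giving the cis-fused iodo carbonate F4. DBU then removes HI through the dienolate to give the cyclic carbonate of the dienone F5, and methanolysis (K2CO3, MeOH) comes back to the route at 12.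

**Further compounds**
F1 | step 20 | (1S,4R)-3,5,5-trimethyl-4-[(1E,3E,5E)-3-methyl-6-(4,4,5,5-tetramethyl-1,3,2-dioxaborolan-2-yl)hexa-1,3,5-trien-1-yl]cyclohex-2-en-1-ol | CC1=C[C@@H](O)CC(C)(C)[C@H]1/C=C/C(C)=C/C=C/B1OC(C)(C)C(C)(C)O1
F2 | step 19 | triphenyl[(2E)-3-{[(trifluoromethyl)sulfonyl]oxy}but-2-en-1-yl]phosphonium bromide | [Br-].FC(F)(F)S(=O)(=O)O/C(C)=C/C[P+](c1ccccc1)(c1ccccc1)c1ccccc1
F3 | step 8 | tert-butyl (1S,4R)-3,5,5-trimethyl-4-[(E)-3-oxobut-1-en-1-yl]cyclohex-2-en-1-yl carbonate | CC1=C[C@@H](OC(=O)OC(C)(C)C)CC(C)(C)[C@H]1/C=C/C(C)=O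
F4 | step 8 | cis-fused 3,4-carbonate of (3S,4S,5S,6R)-3,4-dihydroxy-5-iodo-4,5-dihydro-α-ionone (iodine trans to the carbonate oxygens) | C[C@@]1(I)[C@H]2OC(=O)O[C@H]2CC(C)(C)[C@H]1/C=C/C(C)=O
F5 | step 8 | cyclic 3,4-carbonate of (3S,4R)-3,4-dihydroxy-β-ionone | CC(=O)/C=C/C1=C(C)[C@H]2OC(=O)O[C@H]2CC1(C)C
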